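**Strategy.** Each C18 acyl chain is cut at C12–C13, C14–C15 and C16–C17. The acyclic C13–C16 (Z,Z)-diene with its C17–C18 ethyl end is assembled from an ethyl–copper bond, two acetylene molecules and a primary iodide carrying C7–C12. In one operation lithium diethylcuprate adds syn to acetylene twice and the dienylcuprate is alkylated, so both Z double bonds arise without any reduction. The iodide is the TBS ether of (2E)-6-iodohex-2-en-1-ol. Its E-allylic alcohol later becomes the C8–C9 oxirane ring by Sharpless epoxidation, the chain is extended to the 4,6-diynoic acid, and two such acids are esterified onto 3-O-PMB-sn-glycerol.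

Key step: step 6

Remark: acyl carbons are numbered from the carboxyl carbon (C1); ethyllithium is used as the commercial solution; the glycerol sn-3 oxygen is carried as a PMB ether, since an acetonide cannot be hydrolysed cleanly beside a primary TBS ether and fluoride desilylation of a 1,2-diacylglycerol invites acyl shift.

Step 1
Reactants: 1 4-chlorobutan-1-ol
Product: 3 ethyl (2E)-6-chlorohex-2-enoate, via 4-chlorobutanal 2 (not isolated)
Conditions: TEMPO (cat.), PhI(OAc)2, CH2Cl2, rt; then Ph3P=CHCO2Et, rt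
Reagents that add atoms: ethyl (triphenylphosphoranylidene)acetate, CCOC(=O)C=P(c1ccccc1)(c1ccccc1)c1ccccc1
Why: TEMPO/PhI(OAc)2 oxidises the primary alcohol only as far as the aldehyde, and the stabilised ylide added to the same flask olefinates it E-selectively (one-pot oxidation–Wittig reaction), so volatile 2 need not be isolated.

Step 2
Reactants: 3 ethyl (2E)-6-chlorohex-2-enoate
Product: 4 (2E)-6-chlorohex-2-en-1-ol
Conditions: i-Bu2AlH (DIBAL-H, 2.2 equiv), CH2Cl2, −78 → 0 °C; aqueous Rochelle salt
Reagents that add atoms: none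
Why: i-Bu2AlH reduces the conjugated ester by 1,2-hydride delivery to the allylic alcohol at low temperature (ester reduction), leaving the E double bond and the primary chloride untouched.

Step 3
Reactants: 4 (2E)-6-chlorohex-2-en-1-ol
Product: 5 tert-butyl{[(2E)-6-chlorohex-2-en-1-yl]oxy}dimethylsilane
Conditions: TBSCl, imidazole, CH2Cl2, 0 °C → rt
Reagents that add atoms: tert-butyldimethylsilyl chloride, CC(C)(C)[Si](C)(C)Cl
Why: Imidazole-promoted silylation of a primary allylic alcohol is routine and removes the only acidic proton before the organocopper step.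

Step 4
Reactants: 5 tert-butyl{[(2E)-6-chlorohex-2-en-1-yl]oxy}dimethylsilane
Product: 6 tert-butyl{[(2E)-6-iodohex-2-en-1-yl]oxy}dimethylsilane
Conditions: NaI (3 equiv), NaHCO3 (cat.), acetone, reflux
Reagents that add atoms: sodium iodide, [Na+].[I-]
Why: Finkelstein exchange is driven by precipitation of NaCl from acetone and gives the primary iodide that alkenylcuprates alkylate most readily; the silyl ether is inert to neutral iodide.

Step 5
Reactants: 7 ethyllithium (2 equiv)
Product: 8 lithium diethylcuprate (Et2CuLi)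
Conditions: CuBr·SMe2 (1 equiv), Et2O, −40 °C; the cold solution is carried straight into step 6
Reagents that add atoms: copper bromide–dimethyl sulfide complex CuBr·SMe2, CSC.Br[Cu]
Why: Two equivalents of ethyllithium transmetalate to CuBr to form the lithium dialkylcuprate (organocuprate formation), which is stable in ether at this temperature.

Step 6
Reactants: 8 lithium diethylcuprate; 9 acetylene (4 equiv per cuprate, in two metered portions); 6 tert-butyl{[(2E)-6-iodohex-2-en-1-yl]oxy}dimethylsilane (limiting component)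
Product: 12 tert-butyldimethyl{[(2E,7Z,9Z)-dodeca-2,7,9-trien-1-yl]oxy}silane, via lithium bis[(1Z)-but-1-en-1-yl]cuprate 10 (not isolated), via lithium bis[(1Z,3Z)-hexa-1,3-dien-1-yl]cuprate 11 (not isolated)
Conditions: C2H2 (2 equiv), Et2O, −50 → −25 °C; C2H2 (2 equiv), −10 → 0 °C; then 6, HMPA, P(OEt)3, THF, −40 °C → rt
Reagents that add atoms: none
Why: The ethyl–copper bond adds across acetylene through a four-centre syn transition state to give 10 at −50 to −25 °C, and only on warming to about −10 °C does the less reactive alkenyl–copper bond add in the same syn sense to a second acetylene, giving 11. The closest known reaction type is the carbocupration of acetylene by lithium dialkylcuprates followed by alkylation of the alkenylcuprate with a primary iodide in THF/HMPA with P(OEt)3, which proceeds with retention at the sp2 carbon. No ring is closed and no stereocentre is formed; the two new double bonds (C13=C14 and C15=C16 of the acyl chain) are Z because carbon and copper are delivered to the same face of each alkyne and the vinyl–copper bond is configurationally stable at these temperatures. The step needs exactly two insertions, which metered acetylene and the temperature staging secure because each successive vinylcopper species is less reactive, and it needs substitution at the C–I bond only, which the poor leaving ability of the allylic silyloxy group and the absence of acidic protons in 6 secure.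

Step 7
Reactants: 12 tert-butyldimethyl{[(2E,7Z,9Z)-dodeca-2,7,9-trien-1-yl]oxy}silane
Product: 13 (2E,7Z,9Z)-dodeca-2,7,9-trien-1-ol
Conditions: Bu4NF (TBAF), THF, 0 °C → rt
Reagents that add atoms: none
Why: Fluoride cleaves the Si–O bond (silyl ether deprotection) under conditions that leave all three double bonds unchanged.

Step 8
Reactants: 13 (2E,7Z,9Z)-dodeca-2,7,9-trien-1-ol
Product: 14 [(2S,3S)-3-[(4Z,6Z)-nona-4,6-dien-1-yl]oxiran-2-yl]methanol
Conditions: Ti(OiPr)4 (cat.), L-(+)-diethyl tartrate (cat.), t-BuOOH, 4 Å MS, CH2Cl2, −20 °C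
Reagents that add atoms: tert-butyl hydroperoxide, CC(C)(C)OO
Why: In the Sharpless asymmetric epoxidation the titanium tartrate complex binds the allylic hydroxyl, so only the C2=C3 double bond is oxidised, and with L-(+)-diethyl tartrate on an E-allylic alcohol oxygen is delivered to the face that gives the (2S,3S)-trans-epoxide while the remote Z,Z-diene stays intact.

Step 9
Reactants: 14 [(2S,3S)-3-[(4Z,6Z)-nona-4,6-dien-1-yl]oxiran-2-yl]methanol
Product: 15 (2R,3S)-3-[(4Z,6Z)-nona-4,6-dien-1-yl]oxirane-2-carbaldehyde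
Conditions: Dess–Martin periodinane, NaHCO3, CH2Cl2, 0 °C → rt; crude aldehyde used at once
Reagents that add atoms: none
Why: Buffered Dess–Martin oxidation converts the primary alcohol to the aldehyde under neutral conditions that neither open the oxirane nor epimerise C2 (the descriptor changes from S to R only through the priority rules).

Step 10
Reactants: 15 (2R,3S)-3-[(4Z,6Z)-nona-4,6-dien-1-yl]oxirane-2-carbaldehyde
Product: 16 (2S,3S)-2-ethynyl-3-[(4Z,6Z)-nona-4,6-dien-1-yl]oxirane
Conditions: dimethyl (1-diazo-2-oxopropyl)phosphonate, K2CO3, MeOH, 0 °C → rt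
Reagents that add atoms: dimethyl (1-diazo-2-oxopropyl)phosphonate, COP(=O)(OC)C(=[N+]=[N-])C(C)=O
Why: Methoxide cleaves the Ohira–Bestmann reagent to the diazomethylphosphonate anion, which homologates the aldehyde to the terminal alkyne (Seyferth–Gilbert homologation) under carbonate conditions mild enough for trans-2,3-epoxy aldehydes, so both oxirane stereocentres are carried over.

Step 11
Reactants: 17 pent-4-ynoic acid
Product: 18 5-bromopent-4-ynoic acid
Conditions: Br2, NaOH, H2O, 0 °C; then cold dilute HCl to pH 2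
Reagents that add atoms: bromine, BrBr
Why: Alkaline hypobromite brominates the terminal alkyne C–H of the carboxylate salt (hypohalite halogenation of a 1-alkyne) without adding across the triple bond and without the metal-promoted lactonisation that silver salts could cause.

Step 12
Reactants: 16 (2S,3S)-2-ethynyl-3-[(4Z,6Z)-nona-4,6-dien-1-yl]oxirane; 18 5-bromopent-4-ynoic acid (1.3 equiv, added slowly)
Product: 19 7-[(2S,3S)-3-[(4Z,6Z)-nona-4,6-dien-1-yl]oxiran-2-yl]hepta-4,6-diynoic acid [(8S,9S,13Z,15Z)-8,9-epoxyoctadeca-13,15-diene-4,6-diynoic acid]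
Conditions: CuCl (cat.), NH2OH·HCl, n-BuNH2 (30% aq.), MeOH, 0 °C; cold NaH2PO4/citric acid to pH 4
Reagents that add atoms: none
Why: In the Cadiot–Chodkiewicz coupling the copper acetylide of 16, kept monovalent in copper by hydroxylamine, substitutes the bromoalkyne to give the unsymmetrical 1,3-diyne, and the trans-oxirane and the carboxylate tolerate cold aqueous amine.

Step 13
Reactants: 20 (S)-solketal
Product: 21 (4S)-4-{[(4-methoxybenzyl)oxy]methyl}-2,2-dimethyl-1,3-dioxolane
Conditions: NaH, PMBCl, Bu4NI (cat.), THF/DMF, 0 °C → rt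
Reagents that add atoms: 4-methoxybenzyl chloride, COc1ccc(CCl)cc1
Why: Williamson etherification of the primary alkoxide touches no bond at the stereocentre.

Step 14
Reactants: 21 (4S)-4-{[(4-methoxybenzyl)oxy]methyl}-2,2-dimethyl-1,3-dioxolane
Product: 22 (2R)-3-[(4-methoxybenzyl)oxy]propane-1,2-diol (3-O-PMB-sn-glycerol)
Conditions: AcOH/H2O (4:1), 40 °C
Reagents that add atoms: none
Why: Mild aqueous acid hydrolyses the isopropylidene acetal while the PMB ether is stable (acetal hydrolysis), giving the sn-3 protected glycerol with the stereocentre untouched.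

Step 15
Reactants: 22 (2R)-3-[(4-methoxybenzyl)oxy]propane-1,2-diol; 19 7-[(2S,3S)-3-[(4Z,6Z)-nona-4,6-dien-1-yl]oxiran-2-yl]hepta-4,6-diynoic acid (2.3 equiv)
Product: 23 (2S)-3-[(4-methoxybenzyl)oxy]propane-1,2-diyl bis{7-[(2S,3S)-3-[(4Z,6Z)-nona-4,6-dien-1-yl]oxiran-2-yl]hepta-4,6-diynoate}
Conditions: EDC·HCl, DMAP, CH2Cl2, 0 °C → rt
Reagents that add atoms: none
Why: Carbodiimide activation with DMAP catalysis (Steglich esterification) acylates both the primary and the secondary hydroxyl at or below room temperature without disturbing oxiranes, diynes or dienes, and the glycerol stereocentre is not involved.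

Step 16
Reactants: 23 (2S)-3-[(4-methoxybenzyl)oxy]propane-1,2-diyl bis{7-[(2S,3S)-3-[(4Z,6Z)-nona-4,6-dien-1-yl]oxiran-2-yl]hepta-4,6-diynoate}
Product: 24 (2S)-3-hydroxypropane-1,2-diyl bis{7-[(2S,3S)-3-[(4Z,6Z)-nona-4,6-dien-1-yl]oxiran-2-yl]hepta-4,6-diynoate} (1,2-diacyl-sn-glycerol, CNP0301966.1)
Conditions: DDQ, CH2Cl2/pH 7 phosphate buffer (10:1), 0 °C; chromatography on boric acid-treated silica
Reagents that add atoms: none
Why: DDQ oxidises the electron-rich benzyl ether by hydride abstraction to an oxocarbenium ion that water hydrolyses (oxidative PMB cleavage), a near-neutral deprotection that does not promote 1,2→1,3 acyl shift.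

**Compound list**

1 | 4-chlorobutan-1-ol | OCCCCCl | starting material
2 | 4-chlorobutanal | O=CCCCCl | intermediate
3 | ethyl (2E)-6-chlorohex-2-enoate | CCOC(=O)/C=C/CCCCl | intermediate
4 | (2E)-6-chlorohex-2-en-1-ol | OC/C=C/CCCCl | intermediate
5 | tert-butyl{[(2E)-6-chlorohex-2-en-1-yl]oxy}dimethylsilane | CC(C)(C)[Si](C)(C)OC/C=C/CCCCl | intermediate
6 | tert-butyl{[(2E)-6-iodohex-2-en-1-yl]oxy}dimethylsilane | CC(C)(C)[Si](C)(C)OC/C=C/CCCI | intermediate
7 | ethyllithium | [Li]CC | starting material
8 | lithium diethylcuprate | CC[Cu-]CC.[Li+] | intermediate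
9 | acetylene | C#C | starting material
10 | lithium bis[(1Z)-but-1-en-1-yl]cuprate | CC/C=C\[Cu-]/C=C\CC.[Li+] | intermediate
11 | lithium bis[(1Z,3Z)-hexa-1,3-dien-1-yl]cuprate | CC/C=C\C=C/[Cu-]\C=C/C=C\CC.[Li+] | intermediate
12 | tert-butyldimethyl{[(2E,7Z,9Z)-dodeca-2,7,9-trien-1-yl]oxy}silane | CC(C)(C)[Si](C)(C)OC/C=C/CCC/C=C\C=C/CC | intermediate
13 | (2E,7Z,9Z)-dodeca-2,7,9-trien-1-ol | OC/C=C/CCC/C=C\C=C/CC | intermediate
14 | [(2S,3S)-3-[(4Z,6Z)-nona-4,6-dien-1-yl]oxiran-2-yl]methanol | OC[C@@H]1O[C@H]1CCC/C=C\C=C/CC | intermediate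
15 | (2R,3S)-3-[(4Z,6Z)-nona-4,6-dien-1-yl]oxirane-2-carbaldehyde | O=C[C@@H]1O[C@H]1CCC/C=C\C=C/CC | intermediate
16 | (2S,3S)-2-ethynyl-3-[(4Z,6Z)-nona-4,6-dien-1-yl]oxirane | C#C[C@@H]1O[C@H]1CCC/C=C\C=C/CC | intermediate
17 | pent-4-ynoic acid | OC(=O)CCC#C | starting material
18 | 5-bromopent-4-ynoic acid | OC(=O)CCC#CBr | intermediate
19 | 7-[(2S,3S)-3-[(4Z,6Z)-nona-4,6-dien-1-yl]oxiran-2-yl]hepta-4,6-diynoic acid | OC(=O)CCC#CC#C[C@@H]1O[C@H]1CCC/C=C\C=C/CC | intermediate
20 | (S)-solketal, [(4S)-2,2-dimethyl-1,3-dioxolan-4-yl]methanol | CC1(C)OC[C@H](CO)O1 | starting material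
21 | (4S)-4-{[(4-methoxybenzyl)oxy]methyl}-2,2-dimethyl-1,3-dioxolane | CC1(C)OC[C@H](COCc2ccc(OC)cc2)O1 | intermediate
22 | (2R)-3-[(4-methoxybenzyl)oxy]propane-1,2-diol | OC[C@H](COCc1ccc(OC)cc1)O | intermediate
23 | (2S)-3-[(4-methoxybenzyl)oxy]propane-1,2-diyl bis{7-[(2S,3S)-3-[(4Z,6Z)-nona-4,6-dien-1-yl]oxiran-2-yl]hepta-4,6-diynoate} | CC/C=C\C=C/CCC[C@@H]1O[C@H]1C#CC#CCCC(=O)OC[C@H](COCc2ccc(OC)cc2)OC(=O)CCC#CC#C[C@@H]1O[C@H]1CCC/C=C\C=C/CC | intermediate
24 | (2S)-3-hydroxypropane-1,2-diyl bis{7-[(2S,3S)-3-[(4Z,6Z)-nona-4,6-dien-1-yl]oxiran-2-yl]hepta-4,6-diynoate} | CC/C=C\C=C/CCC[C@@H]1O[C@H]1C#CC#CCCC(=O)OC[C@H](CO)OC(=O)CCC#CC#C[C@@H]1O[C@H]1CCC/C=C\C=C/CC | target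

**Step count**

Total: 16 steps. Longest linear sequence: 12 steps (1, 2, 3, 4, 6, 7, 8, 9, 10, 12, 15, 16) from 4-chlorobutan-1-ol.

**Steps most likely to fail**

Step 6. The second acetylene insertion may stay incomplete, or a third may begin if temperature or gas metering drifts, which would give chain homologues that are hard to separate. Transfer of the dienyl group to the iodide may also be sluggish. The fallback sets out from 6 and comes back at 12. Iodide 6 would be alkylated with LiC≡CH·H2NCH2CH2NH2 in DMSO to give tert-butyldimethyl{[(2E)-oct-2-en-7-yn-1-yl]oxy}silane F1. NBS with catalytic AgNO3 in acetone would convert this into {[(2E)-8-bromooct-2-en-7-yn-1-yl]oxy}(tert-butyl)dimethylsilane F2. Cadiot–Chodkiewicz coupling of F2 with an excess of commercial but-1-yne (CuCl, NH2OH·HCl, n-BuNH2) would give tert-butyl{[(2E)-dodec-2-ene-7,9-diyn-1-yl]oxy}dimethylsilane F3. Reduction of the conjugated diyne with zinc activated by Cu(OAc)2 and AgNO3 in aqueous methanol should then give the Z,Z-diene 12 by twofold cis semi-reduction.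

Step 10. Carbonate in methanol may epimerise the aldehyde α-carbon or open the oxirane by methoxide before homologation is complete. The fallback sets out from 15 and comes back at 19, bypassing 16 and 18. Aldehyde 15 would be treated with CBr4, PPh3 and Et3N in CH2Cl2 at 0 °C (first stage of the Corey–Fuchs sequence) to give (2S,3S)-2-(2,2-dibromoethenyl)-3-[(4Z,6Z)-nona-4,6-dien-1-yl]oxirane F4. NaN(SiMe3)2 in THF at −78 °C would eliminate HBr to give (2S,3S)-2-(bromoethynyl)-3-[(4Z,6Z)-nona-4,6-dien-1-yl]oxirane F5. Cadiot–Chodkiewicz coupling of F5 with pent-4-ynoic acid 17 (CuCl, NH2OH·HCl, n-BuNH2, 0 °C) would lead directly to acid 19.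

Step 16. The acyl groups may shift from the 1,2- to the 1,3-positions during deprotection or chromatography, or DDQ may attack the electron-rich Z,Z-dienes. The fallback sets out from 20 (with acid 19) and comes back at 24, replacing the oxidative deprotection by a buffered fluoride one. (S)-Solketal 20 would be silylated with TBDPSCl and imidazole to tert-butyl{[(4R)-2,2-dimethyl-1,3-dioxolan-4-yl]methoxy}diphenylsilane F6. Aqueous acetic acid would hydrolyse the acetal, which the robust silyl ether survives, to give (2R)-3-{[tert-butyl(diphenyl)silyl]oxy}propane-1,2-diol F7. Steglich diacylation with 19 would give (2R)-3-{[tert-butyl(diphenyl)silyl]oxy}propane-1,2-diyl bis{7-[(2S,3S)-3-[(4Z,6Z)-nona-4,6-dien-1-yl]oxiran-2-yl]hepta-4,6-diynoate} F8. HF·pyridine buffered with excess pyridine in THF at 0 °C would then release 24.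

**Further compounds**

F1 | step 6 | tert-butyldimethyl{[(2E)-oct-2-en-7-yn-1-yl]oxy}silane | CC(C)(C)[Si](C)(C)OC/C=C/CCCC#C
F2 | step 6 | {[(2E)-8-bromooct-2-en-7-yn-1-yl]oxy}(tert-butyl)dimethylsilane | CC(C)(C)[Si](C)(C)OC/C=C/CCCC#CBr
F3 | step 6 | tert-butyl{[(2E)-dodec-2-ene-7,9-diyn-1-yl]oxy}dimethylsilane | CC(C)(C)[Si](C)(C)OC/C=C/CCCC#CC#CCC
F4 | step 10 | (2S,3S)-2-(2,2-dibromoethenyl)-3-[(4Z,6Z)-nona-4,6-dien-1-yl]oxirane | BrC(Br)=C[C@@H]1O[C@H]1CCC/C=C\C=C/CC
F5 | step 10 | (2S,3S)-2-(bromoethynyl)-3-[(4Z,6Z)-nona-4,6-dien-1-yl]oxirane | BrC#C[C@@H]1O[C@H]1CCC/C=C\C=C/CC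
F6 | step 16 | tert-butyl{[(4R)-2,2-dimethyl-1,3-dioxolan-4-yl]methoxy}diphenylsilane | CC1(C)OC[C@H](CO[Si](c2ccccc2)(c2ccccc2)C(C)(C)C)O1
F7 | step 16 | (2R)-3-{[tert-butyl(diphenyl)silyl]oxy}propane-1,2-diol | OC[C@H](CO[Si](c1ccccc1)(c1ccccc1)C(C)(C)C)O
F8 | step 16 | (2R)-3-{[tert-butyl(diphenyl)silyl]oxy}propane-1,2-diyl bis{7-[(2S,3S)-3-[(4Z,6Z)-nona-4,6-dien-1-yl]oxiran-2-yl]hepta-4,6-diynoate} | CC/C=C\C=C/CCC[C@@H]1O[C@H]1C#CC#CCCC(=O)OC[C@H](CO[Si](c2ccccc2)(c2ccccc2)C(C)(C)C)OC(=O)CCC#CC#C[C@@H]1O[C@H]1CCC/C=C\C=C/CC
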